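**Assumption:** locants follow the farnesane chain of the acyclic precursor (C1 = CH–OAc, C2 = CH–OAng, C3 = C(OH)CH3, C4 = CHCl, C5 = CH2, C6 = ring CH carrying C7(=C14H2)–C8H(OH)–C9H2–C10H(OAng)–C11(OH)Me2); metal alkoxide or borate forms of a product that are only hydrolysed on work-up are not numbered separately.

## Retrosynthetic overview

1. Target 23 ⇐ 22 (C8 silyl ether) ⇐ Markovnikov, trans-diaxial chlorohydroxylation of the ring Δ3 alkene of 21 (OH to C3, Cl to C4), after C1 acetate and C2/C10 angelates are in place.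
2. The only ring ⇐ intramolecular type-I carbonyl-ene (Prins-type) closure C1–C6 of the acyclic (3Z,6E)-farnesane aldehyde 17. Loss of a C14 hydrogen gives the 7(14)-methylene, as in farnesyl → bisabolyl cation → β-bisabolene. Chelation through the C2 oxygen sets C1 and C6.
3. 17 ⇐ enal 8 by boron aldol (C8–C9 bond, sets C8) and 1,3-anti reduction (sets C10).
4. 8 ⇐ SeO2 oxidation of Z-diene 7 ⇐ Z-selective Wittig reaction of α-alkoxy ketone 5 (L-glycerate, carries C2) with the homoprenyl ylide.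
5. Ring order: a single six-membered ring, formed in step 11.

## Route

Step 1
Reactants: 1 5-bromo-2-methylpent-2-ene
Product: 2 (4-methylpent-3-en-1-yl)triphenylphosphonium bromide
Conditions: PPh3, MeCN, 80 °C
Reagents that add atoms: triphenylphosphine, c1ccc(cc1)P(c1ccccc1)c1ccccc1
Why: SN2 quaternisation of PPh3 by a primary homoallylic bromide; no stereocentre is involved.

Step 2
Reactants: 3 methyl (S)-2,2-dimethyl-1,3-dioxolane-4-carboxylate
Product: 5 (S)-1-(2,2-dimethyl-1,3-dioxolan-4-yl)ethan-1-one, via Weinreb amide 4 (not isolated)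
Conditions: MeNHOMe·HCl, i-PrMgCl, THF, −20 °C; then MeMgBr, −20 → 0 °C; aq. NH4Cl
Reagents that add atoms: methylmagnesium bromide, C[Mg]Br
Why: One-pot Weinreb amidation and Grignard acylation stops at the ketone through the chelated tetrahedral adduct, and the α-alkoxy stereocentre (future C2) is kept at low temperature.

Step 3
Reactants: 2 (4-methylpent-3-en-1-yl)triphenylphosphonium bromide; 5 (S)-1-(2,2-dimethyl-1,3-dioxolan-4-yl)ethan-1-one
Product: 7 (4R)-2,2-dimethyl-4-[(2Z)-6-methylhepta-2,5-dien-2-yl]-1,3-dioxolane, via phosphorus ylide 6 (not isolated)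
Conditions: KHMDS (0.98 equiv), THF, −78 → 0 °C; then 5, −78 °C → rt
Reagents that add atoms: none
Why: Wittig olefination of an α-alkoxy ketone with a salt-free unstabilised ylide (Still variant) gives the Z-trisubstituted alkene, placing C2 and C5 cis as the later ring closure requires.

Step 4
Reactants: 7 (4R)-2,2-dimethyl-4-[(2Z)-6-methylhepta-2,5-dien-2-yl]-1,3-dioxolane
Product: 8 (2E,5Z)-6-[(4R)-2,2-dimethyl-1,3-dioxolan-4-yl]-2-methylhepta-2,5-dienal
Conditions: SeO2 (1.2 equiv), pyridine (buffer), 1,4-dioxane, 80 °C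
Reagents that add atoms: selenium dioxide, O=[Se]=O
Why: SeO2 allylic oxidation (ene then [2,3]-shift) attacks the E-methyl of the electron-rich terminal gem-dimethyl alkene to give the (E)-enal, while the C3=C4 alkene is deactivated by its allylic oxygen.

Step 5
Reactants: 8 (2E,5Z)-6-[(4R)-2,2-dimethyl-1,3-dioxolan-4-yl]-2-methylhepta-2,5-dienal; 9 3-methyl-3-(trimethylsilyloxy)butan-2-one
Product: 11 (5R,6E,9Z)-10-[(4R)-2,2-dimethyl-1,3-dioxolan-4-yl]-5-hydroxy-2,6-dimethyl-2-(trimethylsilyloxy)undeca-6,9-dien-3-one, via enol borinate 10 (not isolated)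
Conditions: 9, Ipc2BCl of the enantiomeric series that gives the (5R) product, Et3N, Et2O, 0 °C; then 8, −78 → −20 °C; MeOH, pH 7 buffer, 30% H2O2, 0 °C
Reagents that add atoms: none
Why: Paterson boron aldol of a methyl ketone, in which the Ipc2B enolate adds to the Re face of the enal and sets C8 as (R) by reagent control (about 80–90% ee expected; the minor C8 epimer is removed by chromatography at 13 or 18).

Step 6
Reactants: 11 (5R,6E,9Z)-10-[(4R)-2,2-dimethyl-1,3-dioxolan-4-yl]-5-hydroxy-2,6-dimethyl-2-(trimethylsilyloxy)undeca-6,9-dien-3-one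
Product: 13 (3R,5R,6E,9Z)-10-[(4R)-2,2-dimethyl-1,3-dioxolan-4-yl]-2,6-dimethylundeca-6,9-diene-2,3,5-triol, via TMS-protected anti-diol 12 (not isolated)
Conditions: Me4NBH(OAc)3, MeCN/AcOH (1:1), −30 °C; aq. Rochelle salt; then K2CO3 (cat.), MeOH, rt
Reagents that add atoms: none
Why: Evans–Saksena reduction delivers hydride intramolecularly from the C8 alkoxyborohydride through a chair transition state, giving the 1,3-anti diol and setting C10 as (R); methanolysis then removes the tertiary TMS group.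

Step 7
Reactants: 13 (3R,5R,6E,9Z)-10-[(4R)-2,2-dimethyl-1,3-dioxolan-4-yl]-2,6-dimethylundeca-6,9-diene-2,3,5-triol
Product: 14 (3R,5R,6E,9Z)-5-(tert-butyldimethylsilyloxy)-10-[(4R)-2,2-dimethyl-1,3-dioxolan-4-yl]-2,6-dimethylundeca-6,9-diene-2,3-diol
Conditions: TBSCl (1.1 equiv), imidazole, DMF, 0 °C
Reagents that add atoms: tert-butyldimethylsilyl chloride, CC(C)(C)[Si](C)(C)Cl
Why: Sterically controlled silylation: the allylic C8 hydroxyl reacts, while the neopentyl-type C10 hydroxyl and the tertiary C11 hydroxyl do not.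

Step 8
Reactants: 14 (3R,5R,6E,9Z)-5-(tert-butyldimethylsilyloxy)-10-[(4R)-2,2-dimethyl-1,3-dioxolan-4-yl]-2,6-dimethylundeca-6,9-diene-2,3-diol
Product: 15 (2R,3Z,6E,8R,10R)-8-(tert-butyldimethylsilyloxy)-3,7,11-trimethyldodeca-3,6-diene-1,2,10,11-tetrol
Conditions: AcOH/H2O (4:1), 25 °C
Reagents that add atoms: none
Why: Acid hydrolysis of the terminal isopropylidene acetal; the hindered secondary TBS ether survives these mild conditions.

Step 9
Reactants: 15 (2R,3Z,6E,8R,10R)-8-(tert-butyldimethylsilyloxy)-3,7,11-trimethyldodeca-3,6-diene-1,2,10,11-tetrol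
Product: 16 (2R,3Z,6E,8R,10R)-8-(tert-butyldimethylsilyloxy)-3,7,11-trimethyl-1,2,10-tris(triethylsilyloxy)dodeca-3,6-dien-11-ol
Conditions: TESCl (3.6 equiv), imidazole, DMAP (cat.), DMF, 0 → 25 °C
Reagents that add atoms: chlorotriethylsilane, CC[Si](CC)(CC)Cl
Why: Silyl ether formation at the primary and both secondary hydroxyls; the tertiary C11 hydroxyl is not silylated by TESCl/imidazole.

Step 10
Reactants: 16 (2R,3Z,6E,8R,10R)-8-(tert-butyldimethylsilyloxy)-3,7,11-trimethyl-1,2,10-tris(triethylsilyloxy)dodeca-3,6-dien-11-ol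
Product: 17 (2R,3Z,6E,8R,10R)-8-(tert-butyldimethylsilyloxy)-11-hydroxy-3,7,11-trimethyl-2,10-bis(triethylsilyloxy)dodeca-3,6-dienal
Conditions: (COCl)2, DMSO, CH2Cl2, −78 → −35 °C; then i-Pr2NEt, −78 → −20 °C; used crude
Reagents that add atoms: none
Why: Swern oxidation converts the primary TES ether directly to the aldehyde (activated DMSO attacks the least hindered silyl ether oxygen) while secondary silyl ethers and the tertiary alcohol remain, and the cold amine step avoids epimerising C2.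

Step 11
Reactants: 17 (2R,3Z,6E,8R,10R)-8-(tert-butyldimethylsilyloxy)-11-hydroxy-3,7,11-trimethyl-2,10-bis(triethylsilyloxy)dodeca-3,6-dienal
Product: 18 (1S,2R,6R)-6-[(3R,5R)-3-(tert-butyldimethylsilyloxy)-6-hydroxy-6-methyl-5-(triethylsilyloxy)hept-1-en-2-yl]-3-methyl-2-(triethylsilyloxy)cyclohex-3-en-1-ol
Conditions: Me2AlCl (3.5 equiv), CH2Cl2, −78 → −20 °C; aq. Rochelle salt
Reagents that add atoms: none
Why: Intramolecular type-I carbonyl-ene (Prins-type) cyclisation in which Me2AlCl chelates the aldehyde and C2 oxygens (1,2-cis), and because only the C14 methyl (cis to C5 on the 6E alkene) can deliver hydrogen, closure must pass through the chair with axial carbonyl oxygen and equatorial C7, giving the all-cis C1/C2/C6 triad and the 7(14)-methylene.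

Step 12
Reactants: 18 (1S,2R,6R)-6-[(3R,5R)-3-(tert-butyldimethylsilyloxy)-6-hydroxy-6-methyl-5-(triethylsilyloxy)hept-1-en-2-yl]-3-methyl-2-(triethylsilyloxy)cyclohex-3-en-1-ol
Product: 19 (1S,2R,6R)-6-[(3R,5R)-3-(tert-butyldimethylsilyloxy)-6-hydroxy-6-methyl-5-(triethylsilyloxy)hept-1-en-2-yl]-3-methyl-2-(triethylsilyloxy)cyclohex-3-en-1-yl acetate
Conditions: Ac2O (1.5 equiv), pyridine, DMAP (cat.), CH2Cl2, 0 → 25 °C
Reagents that add atoms: acetic anhydride, CC(=O)OC(C)=O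
Why: DMAP-catalysed acetylation of the only free secondary hydroxyl (axial C1–OH); the tertiary C11 hydroxyl is inert under these conditions.

Step 13
Reactants: 19 (1S,2R,6R)-6-[(3R,5R)-3-(tert-butyldimethylsilyloxy)-6-hydroxy-6-methyl-5-(triethylsilyloxy)hept-1-en-2-yl]-3-methyl-2-(triethylsilyloxy)cyclohex-3-en-1-yl acetate
Product: 20 (1S,2R,6R)-6-[(3R,5R)-3-(tert-butyldimethylsilyloxy)-5,6-dihydroxy-6-methylhept-1-en-2-yl]-2-hydroxy-3-methylcyclohex-3-en-1-yl acetate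
Conditions: HF·pyridine, excess pyridine, THF, 0 °C
Reagents that add atoms: none
Why: Buffered fluoride desilylation removes the two TES ethers much faster than the bulkier secondary TBS ether, and the acidic medium suppresses acetate migration.

Step 14
Reactants: 20 (1S,2R,6R)-6-[(3R,5R)-3-(tert-butyldimethylsilyloxy)-5,6-dihydroxy-6-methylhept-1-en-2-yl]-2-hydroxy-3-methylcyclohex-3-en-1-yl acetate
Product: 21 (1S,2R,6R)-1-acetoxy-6-[(3R,5R)-5-angeloyloxy-3-(tert-butyldimethylsilyloxy)-6-hydroxy-6-methylhept-1-en-2-yl]-3-methylcyclohex-3-en-2-yl (Z)-2-methylbut-2-enoate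
Conditions: angelic acid (6 equiv), 2,4,6-trichlorobenzoyl chloride, Et3N, toluene, 25 °C; then 20, 75 °C
Reagents that add atoms: angelic acid, C/C=C(/C)C(=O)O
Why: Yamaguchi-type mixed-anhydride esterification run without DMAP, which avoids Z→E isomerisation to tiglate, acylates both secondary hydroxyls (C2 and C10) and leaves the tertiary hydroxyl free.

Step 15
Reactants: 21 (1S,2R,6R)-1-acetoxy-6-[(3R,5R)-5-angeloyloxy-3-(tert-butyldimethylsilyloxy)-6-hydroxy-6-methylhept-1-en-2-yl]-3-methylcyclohex-3-en-2-yl (Z)-2-methylbut-2-enoate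
Product: 22 (1S,2S,3S,4S,6R)-1-acetoxy-6-[(3R,5R)-5-angeloyloxy-3-(tert-butyldimethylsilyloxy)-6-hydroxy-6-methylhept-1-en-2-yl]-4-chloro-3-hydroxy-3-methylcyclohexan-2-yl (Z)-2-methylbut-2-enoate
Conditions: NCS (1.2 equiv), acetone/H2O (4:1), 0 → 25 °C, dark
Reagents that add atoms: N-chlorosuccinimide, O=C1CCC(=O)N1Cl; water, O
Why: Electrophilic chlorohydroxylation: Cl+ adds to the less hindered α face of the trisubstituted ring alkene and water opens the chloronium ion at tertiary C3 from the β face (Markovnikov and trans-diaxial), giving 3β-OH/4α-Cl, while the exo-methylene is less nucleophilic and shielded by the C8 silyl ether.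

Step 16
Reactants: 22 (1S,2S,3S,4S,6R)-1-acetoxy-6-[(3R,5R)-5-angeloyloxy-3-(tert-butyldimethylsilyloxy)-6-hydroxy-6-methylhept-1-en-2-yl]-4-chloro-3-hydroxy-3-methylcyclohexan-2-yl (Z)-2-methylbut-2-enoate
Product: 23 (1S,2S,3S,4S,6R)-1-acetoxy-6-[(3R,5R)-5-angeloyloxy-3,6-dihydroxy-6-methylhept-1-en-2-yl]-4-chloro-3-hydroxy-3-methylcyclohexan-2-yl (Z)-2-methylbut-2-enoate (target CNP0124048.1)
Conditions: HF·pyridine, THF, 0 → 25 °C
Reagents that add atoms: none
Why: Fluoride-driven TBS cleavage under acidic, non-basic conditions leaves the chlorohydrin (no epoxide closure) and the three esters (no acyl migration) untouched.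

## Compound list

1 | 5-bromo-2-methylpent-2-ene | CC(C)=CCCBr | starting material
2 | (4-methylpent-3-en-1-yl)triphenylphosphonium bromide | CC(C)=CCC[P+](c1ccccc1)(c1ccccc1)c1ccccc1.[Br-] | intermediate
3 | methyl (S)-2,2-dimethyl-1,3-dioxolane-4-carboxylate | COC(=O)[C@@H]1COC(C)(C)O1 | starting material
4 | (S)-N-methoxy-N,2,2-trimethyl-1,3-dioxolane-4-carboxamide (Weinreb amide) | CON(C)C(=O)[C@@H]1COC(C)(C)O1 | intermediate
5 | (S)-1-(2,2-dimethyl-1,3-dioxolan-4-yl)ethan-1-one | CC(=O)[C@@H]1COC(C)(C)O1 | intermediate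
6 | (4-methylpent-3-en-1-ylidene)triphenylphosphorane (ylide) | CC(C)=CCC=P(c1ccccc1)(c1ccccc1)c1ccccc1 | intermediate
7 | (4R)-2,2-dimethyl-4-[(2Z)-6-methylhepta-2,5-dien-2-yl]-1,3-dioxolane | CC(C)=CC/C=C(/C)[C@@H]1COC(C)(C)O1 | intermediate
8 | (2E,5Z)-6-[(4R)-2,2-dimethyl-1,3-dioxolan-4-yl]-2-methylhepta-2,5-dienal | O=C/C(C)=C/C/C=C(/C)[C@@H]1COC(C)(C)O1 | intermediate
9 | 3-methyl-3-(trimethylsilyloxy)butan-2-one | CC(=O)C(C)(C)O[Si](C)(C)C | starting material
10 | diisopinocampheylboron enolate of 9 (enol borinate; one enantiomer, its Ipc groups drawn without stereodescriptors) | C=C(OB(C1CC2CC(C1C)C2(C)C)C1CC2CC(C1C)C2(C)C)C(C)(C)O[Si](C)(C)C | intermediate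
11 | (5R,6E,9Z)-10-[(4R)-2,2-dimethyl-1,3-dioxolan-4-yl]-5-hydroxy-2,6-dimethyl-2-(trimethylsilyloxy)undeca-6,9-dien-3-one | C[Si](C)(C)OC(C)(C)C(=O)C[C@@H](O)/C(C)=C/C/C=C(/C)[C@@H]1COC(C)(C)O1 | intermediate
12 | (3R,5R,6E,9Z)-10-[(4R)-2,2-dimethyl-1,3-dioxolan-4-yl]-2,6-dimethyl-2-(trimethylsilyloxy)undeca-6,9-diene-3,5-diol | C[Si](C)(C)OC(C)(C)[C@H](O)C[C@@H](O)/C(C)=C/C/C=C(/C)[C@@H]1COC(C)(C)O1 | intermediate
13 | (3R,5R,6E,9Z)-10-[(4R)-2,2-dimethyl-1,3-dioxolan-4-yl]-2,6-dimethylundeca-6,9-diene-2,3,5-triol | CC(C)(O)[C@H](O)C[C@@H](O)/C(C)=C/C/C=C(/C)[C@@H]1COC(C)(C)O1 | intermediate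
14 | (3R,5R,6E,9Z)-5-(tert-butyldimethylsilyloxy)-10-[(4R)-2,2-dimethyl-1,3-dioxolan-4-yl]-2,6-dimethylundeca-6,9-diene-2,3-diol | CC(C)(O)[C@H](O)C[C@@H](O[Si](C)(C)C(C)(C)C)/C(C)=C/C/C=C(/C)[C@@H]1COC(C)(C)O1 | intermediate
15 | (2R,3Z,6E,8R,10R)-8-(tert-butyldimethylsilyloxy)-3,7,11-trimethyldodeca-3,6-diene-1,2,10,11-tetrol | CC(C)(O)[C@H](O)C[C@@H](O[Si](C)(C)C(C)(C)C)/C(C)=C/C/C=C(/C)[C@@H](O)CO | intermediate
16 | (2R,3Z,6E,8R,10R)-8-(tert-butyldimethylsilyloxy)-3,7,11-trimethyl-1,2,10-tris(triethylsilyloxy)dodeca-3,6-dien-11-ol | CC(C)(O)[C@H](O[Si](CC)(CC)CC)C[C@@H](O[Si](C)(C)C(C)(C)C)/C(C)=C/C/C=C(/C)[C@@H](O[Si](CC)(CC)CC)CO[Si](CC)(CC)CC | intermediate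
17 | (2R,3Z,6E,8R,10R)-8-(tert-butyldimethylsilyloxy)-11-hydroxy-3,7,11-trimethyl-2,10-bis(triethylsilyloxy)dodeca-3,6-dienal | CC(C)(O)[C@H](O[Si](CC)(CC)CC)C[C@@H](O[Si](C)(C)C(C)(C)C)/C(C)=C/C/C=C(/C)[C@@H](O[Si](CC)(CC)CC)C=O | intermediate
18 | (1S,2R,6R)-6-[(3R,5R)-3-(tert-butyldimethylsilyloxy)-6-hydroxy-6-methyl-5-(triethylsilyloxy)hept-1-en-2-yl]-3-methyl-2-(triethylsilyloxy)cyclohex-3-en-1-ol | C=C([C@H](O[Si](C)(C)C(C)(C)C)C[C@@H](O[Si](CC)(CC)CC)C(C)(C)O)[C@H]1CC=C(C)[C@@H](O[Si](CC)(CC)CC)[C@H]1O | intermediate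
19 | (1S,2R,6R)-6-[(3R,5R)-3-(tert-butyldimethylsilyloxy)-6-hydroxy-6-methyl-5-(triethylsilyloxy)hept-1-en-2-yl]-3-methyl-2-(triethylsilyloxy)cyclohex-3-en-1-yl acetate | C=C([C@H](O[Si](C)(C)C(C)(C)C)C[C@@H](O[Si](CC)(CC)CC)C(C)(C)O)[C@H]1CC=C(C)[C@@H](O[Si](CC)(CC)CC)[C@H]1OC(C)=O | intermediate
20 | (1S,2R,6R)-6-[(3R,5R)-3-(tert-butyldimethylsilyloxy)-5,6-dihydroxy-6-methylhept-1-en-2-yl]-2-hydroxy-3-methylcyclohex-3-en-1-yl acetate | C=C([C@H](O[Si](C)(C)C(C)(C)C)C[C@@H](O)C(C)(C)O)[C@H]1CC=C(C)[C@@H](O)[C@H]1OC(C)=O | intermediate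
21 | (1S,2R,6R)-1-acetoxy-6-[(3R,5R)-5-angeloyloxy-3-(tert-butyldimethylsilyloxy)-6-hydroxy-6-methylhept-1-en-2-yl]-3-methylcyclohex-3-en-2-yl (Z)-2-methylbut-2-enoate | C=C([C@H](O[Si](C)(C)C(C)(C)C)C[C@@H](OC(=O)/C(C)=C\C)C(C)(C)O)[C@H]1CC=C(C)[C@@H](OC(=O)/C(C)=C\C)[C@H]1OC(C)=O | intermediate
22 | (1S,2S,3S,4S,6R)-1-acetoxy-6-[(3R,5R)-5-angeloyloxy-3-(tert-butyldimethylsilyloxy)-6-hydroxy-6-methylhept-1-en-2-yl]-4-chloro-3-hydroxy-3-methylcyclohexan-2-yl (Z)-2-methylbut-2-enoate | C=C([C@H](O[Si](C)(C)C(C)(C)C)C[C@@H](OC(=O)/C(C)=C\C)C(C)(C)O)[C@H]1C[C@H](Cl)[C@@](C)(O)[C@@H](OC(=O)/C(C)=C\C)[C@H]1OC(C)=O | intermediate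
23 | (1S,2S,3S,4S,6R)-1-acetoxy-6-[(3R,5R)-5-angeloyloxy-3,6-dihydroxy-6-methylhept-1-en-2-yl]-4-chloro-3-hydroxy-3-methylcyclohexan-2-yl (Z)-2-methylbut-2-enoate (CNP0124048.1) | C=C([C@H](O)C[C@@H](OC(=O)/C(C)=C\C)C(C)(C)O)[C@H]1C[C@H](Cl)[C@@](C)(O)[C@@H](OC(=O)/C(C)=C\C)[C@H]1OC(C)=O | target

## Step count and risk

Total step count: 16. Longest linear sequence: 15 steps (3 → 5 → 7 → … → 23, steps 2–16; the branch from 1 through step 1 is equally long).

Three steps most likely to fail: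

Step 11 (ene cyclisation). The closure may leave the chelated axial-oxygen chair and give the C1 epimer or a mixture. Fallback: set C1 by hydride reduction instead of in the ene transition state. Setting out from 17, cyclise with a non-chelating Lewis acid (BF3·OEt2, CH2Cl2, −78 °C), which favours the all-equatorial chair and gives, alone or mixed with 18, the equatorial C1-epimeric cyclohexenol F1. Oxidise the crude carbinol with Dess–Martin periodinane/NaHCO3 to the 2,6-cis-diequatorial cyclohexenone F2. Reduce with L-Selectride in THF at −78 °C (equatorial hydride attack gives the axial alcohol), which comes back to the route at 18.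

Step 14 (double angeloylation). Under hot Et3N the C1 acetate may migrate to the free C2 hydroxyl before acylation, the angelate may isomerise to tiglate, and C10 may react sluggishly. Fallback: build the angelate double bonds on the esters. Setting out from 20, acylate both secondary hydroxyls at 0–25 °C (DCC, cat. DMAP, CH2Cl2) with 2-[bis(2,2,2-trifluoroethoxy)phosphoryl]propanoic acid to give the bis(phosphonopropionate) F3. Still–Gennari olefination with acetaldehyde (KHMDS, 18-crown-6, THF, −78 °C) then forms both (Z)-2-methylbut-2-enoates and comes back to the route at 21.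

Step 15 (chlorohydroxylation). Ene-type allylic chlorination, attack at the exo-methylene, or acyl scrambling through a C2/C3 dioxolanylium ion may compete. Fallback: go through the β-epoxide and open it with chloride. Setting out from 20, hydroxyl-directed epoxidation by the allylic C2–OH (VO(acac)2, t-BuOOH, CH2Cl2, 0 °C) gives the syn 3,4-epoxy diol F4. Angeloylation under the step 14 conditions gives the epoxy bis-angelate F5. HCl (1 M in Et2O, CH2Cl2, −20 °C) opens the epoxide trans-diaxially at C4 and comes back to the route at 22.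

## Further compounds

F1 | step 11 | (1R,2R,6R)-6-[(3R,5R)-3-(tert-butyldimethylsilyloxy)-6-hydroxy-6-methyl-5-(triethylsilyloxy)hept-1-en-2-yl]-3-methyl-2-(triethylsilyloxy)cyclohex-3-en-1-ol (C1 epimer of 18) | C=C([C@H](O[Si](C)(C)C(C)(C)C)C[C@@H](O[Si](CC)(CC)CC)C(C)(C)O)[C@H]1CC=C(C)[C@@H](O[Si](CC)(CC)CC)[C@@H]1O
F2 | step 11 | (2R,6R)-6-[(3R,5R)-3-(tert-butyldimethylsilyloxy)-6-hydroxy-6-methyl-5-(triethylsilyloxy)hept-1-en-2-yl]-3-methyl-2-(triethylsilyloxy)cyclohex-3-en-1-one | C=C([C@H](O[Si](C)(C)C(C)(C)C)C[C@@H](O[Si](CC)(CC)CC)C(C)(C)O)[C@H]1CC=C(C)[C@@H](O[Si](CC)(CC)CC)C1=O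
F3 | step 14 | C2,C10-bis{2-[bis(2,2,2-trifluoroethoxy)phosphoryl]propanoate} of 20 (epimer mixture at the two phosphonate-bearing carbons) | C=C([C@H](O[Si](C)(C)C(C)(C)C)C[C@@H](OC(=O)C(C)P(=O)(OCC(F)(F)F)OCC(F)(F)F)C(C)(C)O)[C@H]1CC=C(C)[C@@H](OC(=O)C(C)P(=O)(OCC(F)(F)F)OCC(F)(F)F)[C@H]1OC(C)=O
F4 | step 15 | 3β,4β-epoxide of 20 (epoxide syn to the C2 hydroxyl) | C=C([C@H](O[Si](C)(C)C(C)(C)C)C[C@@H](O)C(C)(C)O)[C@H]1C[C@H]2O[C@@]2(C)[C@@H](O)[C@H]1OC(C)=O
F5 | step 15 | 3β,4β-epoxide of 21 (C2,C10-bis-angelate of F4) | C=C([C@H](O[Si](C)(C)C(C)(C)C)C[C@@H](OC(=O)/C(C)=C\C)C(C)(C)O)[C@H]1C[C@H]2O[C@@]2(C)[C@@H](OC(=O)/C(C)=C\C)[C@H]1OC(C)=O
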